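**Retrosynthetic overview**

1. Ring C is closed last: the (2R,3R)-dihydroflavonol comes from acid-triggered opening of a (2R,3S)-chalcone epoxide with 6-endo O-cyclisation and global deprotection. The epoxide comes from Juliá–Colonna epoxidation of a chalcone made by Claisen–Schmidt union of a ring A acetophenone and a ring B aldehyde.
2. The ring A acetophenone comes from ortho-lithiation/acylation of an aryl–CH2–CH(isopropenyl)(alkyl) arene.
3. Key disconnection at the side-chain stereocentre: two boron-to-carbon 1,2-shifts. A Pd-catalysed enantioselective conjunctive coupling (aryl bromide + vinyl + alkyl boronate) shifts the alkyl chain from B to C and sets the centre; a Zweifel olefination then shifts that carbon, with retention, from B onto the isopropenyl carbon.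
4. Building blocks: resorcinol (rings A and B; ring A gains its third oxygen by Ir C–H borylation/oxidation), 2-methylbut-3-en-2-ol, vinylmagnesium bromide, 2-bromopropene, N-methoxy-N-methylacetamide.
5. Ring order: rings A and B are bought as aromatic rings; ring C is formed in the final step.

Assumption: the (Rp,Rp) antipode of the ferrocenyl bisphosphine named in step 7 is taken to deliver the (R)-boronate; if the sense proves opposite, the mirror-image ligand is used with no other change.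

**Route**

Step 1
Reactants: 1 resorcinol
Product: 2 1,3-bis(methoxymethoxy)benzene
Conditions: MOMCl (2.4 equiv), i-Pr2NEt (3 equiv), CH2Cl2, 0 °C to rt
Reagents that add atoms: chloromethyl methyl ether (MOMCl), COCCl
Why: Williamson-type O-alkylation of both phenols gives the bis-acetal, which later directs ortho-lithiation and is removed by acid.

Step 2
Reactants: 2 1,3-bis(methoxymethoxy)benzene
Product: 4 2-bromo-1,3-bis(methoxymethoxy)benzene, via aryllithium 3 (not isolated)
Conditions: n-BuLi, THF, 0 °C; then BrCH2CH2Br, −78 °C to rt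
Reagents that add atoms: 1,2-dibromoethane, BrCCBr
Why: directed ortho-metalation occurs only at the C–H flanked by both OMOM groups, and the aryllithium is brominated by halophilic attack on the dibromide.

Step 3
Reactants: 4 2-bromo-1,3-bis(methoxymethoxy)benzene
Product: 6 4-bromo-3,5-bis(methoxymethoxy)phenol, via aryl pinacol boronate 5 (not isolated)
Conditions: [Ir(OMe)(cod)]2 (1.5 mol %), 4,4′-di-tert-butyl-2,2′-bipyridine (3 mol %), B2pin2 (0.7 equiv), THF, 70 °C; then NaOH (aq.), H2O2, 0 °C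
Reagents that add atoms: hydrogen peroxide, OO
Why: sterically controlled iridium-catalysed C–H borylation takes the only C–H without an ortho substituent (para to Br), and the boronate is oxidised in the same flask to the phenol (C–H borylation/oxidation).

Step 4
Reactants: 6 4-bromo-3,5-bis(methoxymethoxy)phenol
Product: 7 2-bromo-5-methoxy-1,3-bis(methoxymethoxy)benzene
Conditions: MeI, K2CO3, acetone, 50 °C
Reagents that add atoms: iodomethane, CI
Why: Williamson ether synthesis on the only free phenol installs the future 5-methoxy group.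

Step 5
Reactants: 8 2-methylbut-3-en-2-ol
Product: 9 triethyl[(2-methylbut-3-en-2-yl)oxy]silane
Conditions: Et3SiOTf, 2,6-lutidine, CH2Cl2, 0 °C
Reagents that add atoms: triethylsilyl trifluoromethanesulfonate, CC[Si](CC)(CC)OS(=O)(=O)C(F)(F)F
Why: silylation of the tertiary alcohol with a silyl triflate masks the hydroxyl for the organometallic steps.

Step 6
Reactants: 9 triethyl[(2-methylbut-3-en-2-yl)oxy]silane
Product: 10 triethyl{[2-methyl-4-(4,4,5,5-tetramethyl-1,3,2-dioxaborolan-2-yl)butan-2-yl]oxy}silane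
Conditions: HBpin (1.2 equiv), [IrCl(cod)]2 (1.5 mol %), bis(diphenylphosphino)methane (3 mol %), CH2Cl2, rt
Reagents that add atoms: pinacolborane, CC1(C)OBOC1(C)C
Why: iridium-catalysed anti-Markovnikov hydroboration of the terminal alkene, reinforced by the adjacent quaternary carbon, gives the primary boronate.

Step 7
Reactants: 10 triethyl{[2-methyl-4-(4,4,5,5-tetramethyl-1,3,2-dioxaborolan-2-yl)butan-2-yl]oxy}silane, 11 vinylmagnesium bromide, 7 2-bromo-5-methoxy-1,3-bis(methoxymethoxy)benzene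
Product: 13 2-[(2R)-1-[2,6-bis(methoxymethoxy)-4-methoxyphenyl]-5-methyl-5-(triethylsilyloxy)hexan-2-yl]-4,4,5,5-tetramethyl-1,3,2-dioxaborolane, via vinyl boronate complex 12 (not isolated)
Conditions: 10 (1.3 equiv), CH2=CHMgBr (1.3 equiv), NaOTf (2.6 equiv), THF, 0 °C to rt; then 7 (1.0 equiv), Pd(OAc)2 (3 mol %), ligand L (3.6 mol %), THF, 60 °C, 16 h; L = (αS,αS)-2,2′-bis[α-(dimethylamino)benzyl]-(Rp,Rp)-1,1′-bis[bis(4-methoxy-3,5-dimethylphenyl)phosphino]ferrocene
Reagents that add atoms: none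
Why: Proposed new method: an enantioselective palladium-induced 1,2-shift (conjunctive cross-coupling) that pairs a 2,6-dialkoxy, electron-rich aryl bromide with a silyloxyalkyl migrating group, a combination not yet shown; zerovalent palladium inserts into the C–Br bond of 7, NaOTf removes bromide to leave a cationic aryl divalent palladium that binds the vinyl group of 12, the alkyl chain shifts from boron to the alpha carbon anti to palladium as the Pd–C(beta) bond forms (the chiral bisphosphine pocket selects the alkene face and so the R centre), and reductive elimination, helped by the two ortho substituents, makes the aryl–CH2 bond, while the chelating ligand leaves no site for direct transmetalation of the vinyl group; closest known reaction type: Pd/ferrocenyl-bisphosphine conjunctive coupling of vinyl boron ate complexes with unhindered aryl triflates or bromides.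

Step 8
Reactants: 13 2-[(2R)-1-[2,6-bis(methoxymethoxy)-4-methoxyphenyl]-5-methyl-5-(triethylsilyloxy)hexan-2-yl]-4,4,5,5-tetramethyl-1,3,2-dioxaborolane, 14 2-bromopropene
Product: 18 5-methoxy-1,3-bis(methoxymethoxy)-2-[(2R)-5-methyl-2-(prop-1-en-2-yl)-5-(triethylsilyloxy)hexyl]benzene, via isopropenyllithium 15 (not isolated), via lithium boronate complex 16 (not isolated), via iodoalkyl boronate 17 (not isolated)
Conditions: 14, t-BuLi (2 equiv per 14), THF, −78 °C; add 13, −78 °C; I2, MeOH, −78 °C; NaOMe, MeOH, −78 °C to rt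
Reagents that add atoms: none
Why: Zweifel olefination, in which iodine activates the alkenyl group of the ate complex, the secondary carbon shifts from boron to carbon with retention, and anti elimination of boron and iodide leaves the isopropenyl group on an unchanged R centre.

Step 9
Reactants: 18 5-methoxy-1,3-bis(methoxymethoxy)-2-[(2R)-5-methyl-2-(prop-1-en-2-yl)-5-(triethylsilyloxy)hexyl]benzene, 19 N-methoxy-N-methylacetamide
Product: 21 1-{6-methoxy-2,4-bis(methoxymethoxy)-3-[(2R)-5-methyl-2-(prop-1-en-2-yl)-5-(triethylsilyloxy)hexyl]phenyl}ethan-1-one, via aryllithium 20 (not isolated)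
Conditions: n-BuLi, THF, 0 °C; then 19, −78 °C to 0 °C; H2O
Reagents that add atoms: none
Why: directed ortho-metalation at a ring C–H flanked by OMOM and OMe (the two such positions are equivalent), then Weinreb ketone synthesis, whose chelated tetrahedral adduct prevents over-addition.

Step 10
Reactants: 2 1,3-bis(methoxymethoxy)benzene
Product: 22 1-bromo-2,4-bis(methoxymethoxy)benzene
Conditions: NBS (1.0 equiv), MeCN, 0 °C
Reagents that add atoms: N-bromosuccinimide, O=C1CCC(=O)N1Br
Why: electrophilic aromatic bromination goes para to one OMOM and ortho to the other, the most activated unhindered position.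

Step 11
Reactants: 22 1-bromo-2,4-bis(methoxymethoxy)benzene
Product: 24 2,4-bis(methoxymethoxy)benzaldehyde, via aryllithium 23 (not isolated)
Conditions: n-BuLi, THF, −78 °C; then DMF, −78 °C to rt; H2O
Reagents that add atoms: N,N-dimethylformamide, CN(C)C=O
Why: bromine–lithium exchange followed by Bouveault formylation places the aldehyde where the bromine was.

Step 12
Reactants: 21 1-{6-methoxy-2,4-bis(methoxymethoxy)-3-[(2R)-5-methyl-2-(prop-1-en-2-yl)-5-(triethylsilyloxy)hexyl]phenyl}ethan-1-one, 24 2,4-bis(methoxymethoxy)benzaldehyde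
Product: 25 (2E)-3-[2,4-bis(methoxymethoxy)phenyl]-1-{6-methoxy-2,4-bis(methoxymethoxy)-3-[(2R)-5-methyl-2-(prop-1-en-2-yl)-5-(triethylsilyloxy)hexyl]phenyl}prop-2-en-1-one
Conditions: KOH, EtOH/THF, rt
Reagents that add atoms: none
Why: Claisen–Schmidt aldol condensation of a methyl ketone with a non-enolisable aldehyde gives the E-enone after E1cB dehydration.

Step 13
Reactants: 25 (2E)-3-[2,4-bis(methoxymethoxy)phenyl]-1-{6-methoxy-2,4-bis(methoxymethoxy)-3-[(2R)-5-methyl-2-(prop-1-en-2-yl)-5-(triethylsilyloxy)hexyl]phenyl}prop-2-en-1-one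
Product: 26 [(2R,3S)-3-[2,4-bis(methoxymethoxy)phenyl]oxiran-2-yl]{6-methoxy-2,4-bis(methoxymethoxy)-3-[(2R)-5-methyl-2-(prop-1-en-2-yl)-5-(triethylsilyloxy)hexyl]phenyl}methanone
Conditions: poly-L-leucine, urea–H2O2, DBU, THF, rt
Reagents that add atoms: hydrogen peroxide (as its urea adduct), OO
Why: Juliá–Colonna asymmetric Weitz–Scheffer epoxidation, in which the helical poly-L-leucine delivers hydroperoxide to the enone face that gives the (2R,3S)-trans-epoxide, and the nucleophilic oxidant leaves the isopropenyl group untouched.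

Step 14
Reactants: 26 [(2R,3S)-3-[2,4-bis(methoxymethoxy)phenyl]oxiran-2-yl]{6-methoxy-2,4-bis(methoxymethoxy)-3-[(2R)-5-methyl-2-(prop-1-en-2-yl)-5-(triethylsilyloxy)hexyl]phenyl}methanone
Product: 29 (2R,3R)-2-(2,4-dihydroxyphenyl)-3,7-dihydroxy-8-[(2R)-5-hydroxy-5-methyl-2-(prop-1-en-2-yl)hexyl]-5-methoxy-2,3-dihydro-4H-chromen-4-one, via methoxy hydroxy ketone 27 (not isolated), via deprotected methoxy hydroxy ketone 28 (not isolated)
Conditions: HCl (3 M aq.), MeOH/THF, 45 °C
Reagents that add atoms: none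
Why: acid-mediated epoxide opening at the benzylic carbon, acetal and silyl ether solvolysis, and SN1-type 6-endo closure of ring C by the freed ortho phenol onto the cation stabilised by the 2,4-dioxygenated aryl; C3 keeps the R configuration of the epoxide alpha carbon and C2 settles as the trans (2R) isomer under thermodynamic control.

**Compound list**

1 | resorcinol (benzene-1,3-diol) | Oc1cccc(O)c1 | starting material
2 | 1,3-bis(methoxymethoxy)benzene | COCOc1cccc(OCOC)c1 | intermediate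
3 | [2,6-bis(methoxymethoxy)phenyl]lithium | [Li]c1c(OCOC)cccc1OCOC | intermediate
4 | 2-bromo-1,3-bis(methoxymethoxy)benzene | COCOc1cccc(OCOC)c1Br | intermediate
5 | 2-[4-bromo-3,5-bis(methoxymethoxy)phenyl]-4,4,5,5-tetramethyl-1,3,2-dioxaborolane | COCOc1cc(B2OC(C)(C)C(C)(C)O2)cc(OCOC)c1Br | intermediate
6 | 4-bromo-3,5-bis(methoxymethoxy)phenol | COCOc1cc(O)cc(OCOC)c1Br | intermediate
7 | 2-bromo-5-methoxy-1,3-bis(methoxymethoxy)benzene | COCOc1cc(OC)cc(OCOC)c1Br | intermediate
8 | 2-methylbut-3-en-2-ol | C=CC(C)(C)O | starting material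
9 | triethyl[(2-methylbut-3-en-2-yl)oxy]silane | C=CC(C)(C)O[Si](CC)(CC)CC | intermediate
10 | triethyl{[2-methyl-4-(4,4,5,5-tetramethyl-1,3,2-dioxaborolan-2-yl)butan-2-yl]oxy}silane | CC[Si](CC)(CC)OC(C)(C)CCB1OC(C)(C)C(C)(C)O1 | intermediate
11 | vinylmagnesium bromide (ethenylmagnesium bromide) | C=C[Mg]Br | starting material
12 | bromomagnesium ethenyl[3-methyl-3-(triethylsilyloxy)butyl](pinacolato)borate | C=C[B-]1(CCC(C)(C)O[Si](CC)(CC)CC)OC(C)(C)C(C)(C)O1.[Mg+]Br | intermediate
13 | 2-[(2R)-1-[2,6-bis(methoxymethoxy)-4-methoxyphenyl]-5-methyl-5-(triethylsilyloxy)hexan-2-yl]-4,4,5,5-tetramethyl-1,3,2-dioxaborolane | CC1(C)OB(OC1(C)C)[C@H](CCC(C)(C)O[Si](CC)(CC)CC)Cc1c(OCOC)cc(OC)cc1OCOC | intermediate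
14 | 2-bromopropene | C=C(C)Br | starting material
15 | isopropenyllithium (prop-1-en-2-yllithium) | [Li]C(C)=C | intermediate
16 | lithium [(2R)-1-[2,6-bis(methoxymethoxy)-4-methoxyphenyl]-5-methyl-5-(triethylsilyloxy)hexan-2-yl](pinacolato)(prop-1-en-2-yl)borate | [Li+].C=C(C)[B-]1(OC(C)(C)C(C)(C)O1)[C@H](CCC(C)(C)O[Si](CC)(CC)CC)Cc1c(OCOC)cc(OC)cc1OCOC | intermediate
17 | 2-[(3R)-3-{[2,6-bis(methoxymethoxy)-4-methoxyphenyl]methyl}-1-iodo-2,6-dimethyl-6-(triethylsilyloxy)heptan-2-yl]-4,4,5,5-tetramethyl-1,3,2-dioxaborolane (both epimers at C2) | CC1(C)OB(OC1(C)C)C(C)(CI)[C@H](CCC(C)(C)O[Si](CC)(CC)CC)Cc1c(OCOC)cc(OC)cc1OCOC | intermediate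
18 | 5-methoxy-1,3-bis(methoxymethoxy)-2-[(2R)-5-methyl-2-(prop-1-en-2-yl)-5-(triethylsilyloxy)hexyl]benzene | C=C(C)[C@H](CCC(C)(C)O[Si](CC)(CC)CC)Cc1c(OCOC)cc(OC)cc1OCOC | intermediate
19 | N-methoxy-N-methylacetamide | CC(=O)N(C)OC | starting material
20 | {6-methoxy-2,4-bis(methoxymethoxy)-3-[(2R)-5-methyl-2-(prop-1-en-2-yl)-5-(triethylsilyloxy)hexyl]phenyl}lithium | C=C(C)[C@H](CCC(C)(C)O[Si](CC)(CC)CC)Cc1c(OCOC)c([Li])c(OC)cc1OCOC | intermediate
21 | 1-{6-methoxy-2,4-bis(methoxymethoxy)-3-[(2R)-5-methyl-2-(prop-1-en-2-yl)-5-(triethylsilyloxy)hexyl]phenyl}ethan-1-one | C=C(C)[C@H](CCC(C)(C)O[Si](CC)(CC)CC)Cc1c(OCOC)c(C(C)=O)c(OC)cc1OCOC | intermediate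
22 | 1-bromo-2,4-bis(methoxymethoxy)benzene | COCOc1ccc(Br)c(OCOC)c1 | intermediate
23 | [2,4-bis(methoxymethoxy)phenyl]lithium | [Li]c1ccc(OCOC)cc1OCOC | intermediate
24 | 2,4-bis(methoxymethoxy)benzaldehyde | COCOc1ccc(C=O)c(OCOC)c1 | intermediate
25 | (2E)-3-[2,4-bis(methoxymethoxy)phenyl]-1-{6-methoxy-2,4-bis(methoxymethoxy)-3-[(2R)-5-methyl-2-(prop-1-en-2-yl)-5-(triethylsilyloxy)hexyl]phenyl}prop-2-en-1-one | C=C(C)[C@H](CCC(C)(C)O[Si](CC)(CC)CC)Cc1c(OCOC)c(C(=O)/C=C/c2ccc(OCOC)cc2OCOC)c(OC)cc1OCOC | intermediate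
26 | [(2R,3S)-3-[2,4-bis(methoxymethoxy)phenyl]oxiran-2-yl]{6-methoxy-2,4-bis(methoxymethoxy)-3-[(2R)-5-methyl-2-(prop-1-en-2-yl)-5-(triethylsilyloxy)hexyl]phenyl}methanone | C=C(C)[C@H](CCC(C)(C)O[Si](CC)(CC)CC)Cc1c(OCOC)c(C(=O)[C@@H]2O[C@H]2c3ccc(OCOC)cc3OCOC)c(OC)cc1OCOC | intermediate
27 | (2R)-3-[2,4-bis(methoxymethoxy)phenyl]-2-hydroxy-3-methoxy-1-{6-methoxy-2,4-bis(methoxymethoxy)-3-[(2R)-5-methyl-2-(prop-1-en-2-yl)-5-(triethylsilyloxy)hexyl]phenyl}propan-1-one (both C3 epimers) | C=C(C)[C@H](CCC(C)(C)O[Si](CC)(CC)CC)Cc1c(OCOC)c(C(=O)[C@H](O)C(OC)c2ccc(OCOC)cc2OCOC)c(OC)cc1OCOC | intermediate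
28 | (2R)-3-(2,4-dihydroxyphenyl)-1-{2,4-dihydroxy-3-[(2R)-5-hydroxy-5-methyl-2-(prop-1-en-2-yl)hexyl]-6-methoxyphenyl}-2-hydroxy-3-methoxypropan-1-one (both C3 epimers) | C=C(C)[C@H](CCC(C)(C)O)Cc1c(O)c(C(=O)[C@H](O)C(OC)c2ccc(O)cc2O)c(OC)cc1O | intermediate
29 | (2R,3R)-2-(2,4-dihydroxyphenyl)-3,7-dihydroxy-8-[(2R)-5-hydroxy-5-methyl-2-(prop-1-en-2-yl)hexyl]-5-methoxy-2,3-dihydro-4H-chromen-4-one (CID44584091) | C=C(C)[C@H](CCC(C)(C)O)Cc1c(O)cc(OC)c2c1O[C@H](c1ccc(O)cc1O)[C@@H](O)C2=O | target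

**Step count**

Total steps: 14. Longest linear sequence: 10 steps (1, 2, 3, 4, 7, 8, 9, 12, 13, 14).

**Steps most likely to fail and their fallbacks**

Step 7 (the proposed new coupling). Oxidative addition to the hindered, electron-rich bromide may be slow, and direct Suzuki transfer of the vinyl group may compete. The fallback uses known lithiation–borylation chemistry, sets out from 7 and rejoins at 13. Bromine–lithium exchange on 7 (n-BuLi, THF, −78 °C) gives [2,6-bis(methoxymethoxy)-4-methoxyphenyl]lithium F1, which is trapped with 2-isopropoxy-4,4,5,5-tetramethyl-1,3,2-dioxaborolane to give the aryl pinacol boronate F2. Matteson homologation (BrCH2Cl, n-BuLi, THF, −78 °C to rt) converts F2 into the benzyl pinacol boronate F3. Separately, γ-butyrolactone and MeMgBr give 4-methylpentane-1,4-diol F4. i-Pr2NCOCl/Et3N carbamoylates its primary hydroxyl to 4-hydroxy-4-methylpentyl N,N-diisopropylcarbamate F5, and Et3SiOTf/2,6-lutidine gives the silyl ether carbamate F6. Deprotonation of F6 with s-BuLi/(−)-sparteine (Et2O, −78 °C) gives the (S)-lithiated carbamate F7. Addition of F3 forms, with retention, the boronate complex F8. Warming (MgBr2·OEt2, Et2O, reflux) triggers the stereospecific 1,2-shift of the benzyl group with inversion at carbon and loss of the carbamate, giving the (R)-boronate 13.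

Step 13 (asymmetric epoxidation). The twisted, electron-rich enone may react slowly or with modest enantioselectivity. The fallback sets out from 25 and rejoins at 29, replacing reagent control by separation of diastereomers. Chalcone 25 is epoxidised without a chiral catalyst (H2O2, NaOH, MeOH/THF, 0 °C), which gives 26 together with an equal amount of the (2S,3R)-epoxide diastereomer F9. The mixture is taken through the acid treatment of step 14, in which F9 passes through the (2S)-methoxy hydroxy ketone F10 and the deprotected (2S)-methoxy hydroxy ketone F11 to the (2S,3S)-dihydroflavonol diastereomer F12. Because the side-chain centre is fixed as R, 29 and F12 are diastereomers and are separated by preparative HPLC (chiral stationary phase if needed).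

Step 14 (acid cascade). The isopropenyl group can cyclise onto the 7-hydroxyl, the tertiary alcohol can ionise, and the epoxide can divert to aroyl-shift products. The fallback sets out from 26 and rejoins at 29, separating deprotection from ring closure. The silyl ether of 26 is cleaved first (n-Bu4NF buffered with AcOH, THF, 0 °C) to give the hydroxy epoxide F13. ZnBr2/n-PrSH (CH2Cl2, 0 °C) then removes the four MOM groups under nearly neutral conditions and opens the epoxide at the benzylic carbon, giving the propylsulfanyl hydroxy ketone F14. AgBF4 (CH2Cl2/acetone, 0 °C) abstracts the thiolate, and the ortho phenol closes ring C to give 29.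

**Further compounds**

F1 | step 7 | [2,6-bis(methoxymethoxy)-4-methoxyphenyl]lithium | [Li]c1c(OCOC)cc(OC)cc1OCOC
F2 | step 7 | 2-[2,6-bis(methoxymethoxy)-4-methoxyphenyl]-4,4,5,5-tetramethyl-1,3,2-dioxaborolane | COCOc1cc(OC)cc(OCOC)c1B1OC(C)(C)C(C)(C)O1
F3 | step 7 | 2-{[2,6-bis(methoxymethoxy)-4-methoxyphenyl]methyl}-4,4,5,5-tetramethyl-1,3,2-dioxaborolane | CC1(C)OB(Cc2c(OCOC)cc(OC)cc2OCOC)OC1(C)C
F4 | step 7 | 4-methylpentane-1,4-diol | CC(C)(O)CCCO
F5 | step 7 | 4-hydroxy-4-methylpentyl N,N-diisopropylcarbamate | CC(C)N(C(C)C)C(=O)OCCCC(C)(C)O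
F6 | step 7 | 4-methyl-4-(triethylsilyloxy)pentyl N,N-diisopropylcarbamate | CC(C)N(C(C)C)C(=O)OCCCC(C)(C)O[Si](CC)(CC)CC
F7 | step 7 | (1S)-1-lithio-4-methyl-4-(triethylsilyloxy)pentyl N,N-diisopropylcarbamate (sparteine complex) | CC(C)N(C(C)C)C(=O)O[C@@H]([Li])CCC(C)(C)O[Si](CC)(CC)CC
F8 | step 7 | lithium {[2,6-bis(methoxymethoxy)-4-methoxyphenyl]methyl}{1-[(diisopropylcarbamoyl)oxy]-4-methyl-4-(triethylsilyloxy)pentyl}(pinacolato)borate (configuration at carbon as in F7) | [Li+].CC(C)N(C(C)C)C(=O)O[C@@H]([B-]1(Cc2c(OCOC)cc(OC)cc2OCOC)OC(C)(C)C(C)(C)O1)CCC(C)(C)O[Si](CC)(CC)CC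
F9 | step 13 | [(2S,3R)-3-[2,4-bis(methoxymethoxy)phenyl]oxiran-2-yl]{6-methoxy-2,4-bis(methoxymethoxy)-3-[(2R)-5-methyl-2-(prop-1-en-2-yl)-5-(triethylsilyloxy)hexyl]phenyl}methanone | C=C(C)[C@H](CCC(C)(C)O[Si](CC)(CC)CC)Cc1c(OCOC)c(C(=O)[C@H]2O[C@@H]2c3ccc(OCOC)cc3OCOC)c(OC)cc1OCOC
F10 | step 13 | (2S)-3-[2,4-bis(methoxymethoxy)phenyl]-2-hydroxy-3-methoxy-1-{6-methoxy-2,4-bis(methoxymethoxy)-3-[(2R)-5-methyl-2-(prop-1-en-2-yl)-5-(triethylsilyloxy)hexyl]phenyl}propan-1-one (both C3 epimers) | C=C(C)[C@H](CCC(C)(C)O[Si](CC)(CC)CC)Cc1c(OCOC)c(C(=O)[C@@H](O)C(OC)c2ccc(OCOC)cc2OCOC)c(OC)cc1OCOC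
F11 | step 13 | (2S)-3-(2,4-dihydroxyphenyl)-1-{2,4-dihydroxy-3-[(2R)-5-hydroxy-5-methyl-2-(prop-1-en-2-yl)hexyl]-6-methoxyphenyl}-2-hydroxy-3-methoxypropan-1-one (both C3 epimers) | C=C(C)[C@H](CCC(C)(C)O)Cc1c(O)c(C(=O)[C@@H](O)C(OC)c2ccc(O)cc2O)c(OC)cc1O
F12 | step 13 | (2S,3S)-2-(2,4-dihydroxyphenyl)-3,7-dihydroxy-8-[(2R)-5-hydroxy-5-methyl-2-(prop-1-en-2-yl)hexyl]-5-methoxy-2,3-dihydro-4H-chromen-4-one | C=C(C)[C@H](CCC(C)(C)O)Cc1c(O)cc(OC)c2c1O[C@@H](c1ccc(O)cc1O)[C@H](O)C2=O
F13 | step 14 | [(2R,3S)-3-[2,4-bis(methoxymethoxy)phenyl]oxiran-2-yl]{3-[(2R)-5-hydroxy-5-methyl-2-(prop-1-en-2-yl)hexyl]-6-methoxy-2,4-bis(methoxymethoxy)phenyl}methanone | C=C(C)[C@H](CCC(C)(C)O)Cc1c(OCOC)c(C(=O)[C@@H]2O[C@H]2c3ccc(OCOC)cc3OCOC)c(OC)cc1OCOC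
F14 | step 14 | (2S)-3-(2,4-dihydroxyphenyl)-1-{2,4-dihydroxy-3-[(2R)-5-hydroxy-5-methyl-2-(prop-1-en-2-yl)hexyl]-6-methoxyphenyl}-2-hydroxy-3-(propylsulfanyl)propan-1-one (C2 arranged as in 26, the descriptor changes because sulfur raises the rank of C3; both C3 epimers) | C=C(C)[C@H](CCC(C)(C)O)Cc1c(O)c(C(=O)[C@H](O)C(SCCC)c2ccc(O)cc2O)c(OC)cc1O
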